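## Analysis of the target

Target **23** is a cis-fused bicyclo[5.3.0]decane (hydroazulene) of the daucane type. The ring atoms are numbered C1 (CH carrying the 4-methoxybenzoate), C2 (CH2), C3 (methyl-bearing alkene carbon), C4 (alkene CH), C5 (ketone), C6 (quaternary carbon with the angular methyl), C7 and C8 (CH2), C9 (carbinol carbon with isopropyl) and C10 (ring-fusion CH). The cycloheptenone is C1–C2–C3–C4–C5–C6–C10 and the cyclopentane is C6–C7–C8–C9–C10.

There are four stereocentres. The angular methyl, H10 and the C9 hydroxyl lie on one face. The isopropyl group and the C1 acyloxy group lie on the other, so the ester sits on the concave side next to the isopropyl group.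

The enone has an acidic C2 methylene and an acyloxy leaving group at C1, so base can expel 4-methoxybenzoate by vinylogous elimination. Whenever C1 is a ketone, the C9 hydroxyl is in a β-hydroxy ketone and can undergo retro-aldol cleavage.

The difficulties are the quaternary ring-fusion centre next to the ketone, a C9/C10/C1 triad with a cis fusion that cannot be left to equilibration, an oxygen on the hindered face of C1, and two trisubstituted alkenes that must be told apart.

The strategy rests on the array C3=C4, oxygen at C5 and quaternary C6. This is what a [3,3] shift leaves behind when a cyclopropane made of C1, C2 and C3 carries a C4=C5 enol ether on C3 and the C10=C6 bond of a cyclopentenone on C1.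

## Retrosynthetic reasoning

**23 ⇒ 22 ⇒ 21.** The C5 ketone is carried as a silyl ether and is released last. The base-sensitive δ-acyloxy enone then exists only in the final, buffered oxidation.

**21 ⇒ 19 + 20.** The ester C–O bond is cut with retention at C1. An inverting esterification of the C1 epimer was not chosen: the acid would have to attack from the concave face, past the cis-vicinal isopropyl group, and elimination towards C2 would be favoured.

**19 ⇒ 18 ⇒ 17.** The C1 configuration is corrected through ketone **18**. Hydride should attack the convex face, anti to the isopropyl group, and place the oxygen where the target has it.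

**17 ⇒ 14 (through 15 and 16).** The C1–O and C10–H bonds come from the C10=C1 alkene. An untethered borane would have to choose between two trisubstituted alkenes and between two hindered faces. A silicon hydride tethered to the C9 oxygen reaches only C10=C1 and adds H to C10 on the hydroxyl face, which is the cis ring fusion.

**14 ⇒ 13.** The C9–isopropyl bond is cut while C10 is still sp2. The carbonyl then sits in a flat cyclopentenone whose upper face is screened by the angular methyl. With a tetrahedral C10 the nucleophile would take the convex face and give the wrong epimer.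

**13 ⇒ 12.** The C5–C6 bond is cut, and with it the seven-membered ring, by a retro-Cope rearrangement that re-forms the C1–C3 bond. The forward reaction makes the ring and the quaternary centre, and puts both alkenes and the C5 oxygen in place in one thermal step, with chirality passed on from the cyclopropane.

**12 ⇒ 8 + 9.** The C1–C10 bond is cut as a cyclopropyl–alkenyl cross-coupling with retention. Joining the fragments last keeps the enone out of the homologation and enol silylation, where it would compete for ylide and silylating agent.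

**8 ⇒ 7 ⇒ 6 ⇒ 5 ⇒ 4.** The E enol ether comes from aldehyde **7**, and **7** from carbinol **4** by a one-carbon homologation. A homoallylic alcohol would save two steps, but reagent-controlled cyclopropanation is dependable only for allylic alcohols.

**4 ⇒ 3.** The cyclopropane methylene (C2) is removed to give a Z allylic alcohol. The Z geometry becomes the cis relationship of the two future alkenyl groups, and the hydroxyl anchors the chiral controller.

**3 ⇒ 1.** The C3–methyl bond and the C–I bond come from anti carbometalation of **1**, which puts the metal, and then iodine, cis to the hydroxymethyl group.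

## Alternatives that were turned down

**Alternative 1:** one-carbon ring expansion of a cis-hydrindanone.
- **Disconnection:** C4 is excised, cutting C3–C4 and C4–C5 and leading to the tetrasubstituted silyl enol ether A1.
- **Key step:** Et2Zn/CH2I2 cyclopropanates the enol ether, FeCl3 cleaves the internal bond to a β-chloro ketone, and NaOAc eliminates it to give A2, one deprotection from the target.
- **For it:** all four stereocentres are set on a rigid, predictable hydrindane. Enolisation can only go towards C3 because C6 is quaternary. The sequence after the key step is the shortest of all.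
- **Against it:** the key step adds one carbon and no stereocentre, so the whole stereochemical load falls on a long linear prelude. Methylene transfer to a tetrasubstituted enol ether beside a quaternary carbon is the sterically worst case. The labile anisate must survive FeCl3 and the elimination, which must also go towards C4 and not C2.
- **Comparison:** it is stronger in end-game brevity. The chosen route builds the seven-membered ring early from small fragments and does not expose the finished ester to ring-expansion conditions.

**Alternative 2:** Nazarov cyclisation.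
- **Disconnection:** C6–C7 is cut, leading to the cross-conjugated dienone A3 on a preformed seven-membered ring.
- **Key step:** a Lewis acid such as Sc(OTf)3 triggers conrotatory closure of the pentadienyl cation, and loss of the C1 proton gives A4.
- **For it:** A3 is a few steps from a cycloheptenone. The step is catalytic, creates the quaternary C6 and gives the same C9 enone as **13**, so the same end-game logic applies.
- **Against it:** A4 lacks the C3 methyl and the C3=C4 alkene, which cost a dehydrogenation, a conjugate methylation and a second dehydrogenation. A3 is an unpolarised divinyl ketone with a bare vinyl terminus. The cation next to the new quaternary carbon invites 1,2-shifts, the proton can be lost towards C7, and torquoselectivity rests on one allylic silyloxy group.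
- **Comparison:** it is as good at forging C6 and better in precursor simplicity. The chosen rearrangement offers the complete carbon skeleton, both alkenes in their final places and neutral thermal conditions.

Key step: step 8

Remark: **9** is taken as a purchased compound; if it is not available, bromination–dehydrobromination of 3-methylcyclopent-2-en-1-one gives it in one step.

## Route

Step 1
Reactants: 1 prop-2-yn-1-ol
Product: 3 (Z)-3-iodo-2-methylprop-2-en-1-ol, via chelated (Z)-alkenylmagnesium alkoxide 2 (not isolated)
Conditions: MeMgBr (3 equiv), CuI (10 mol%), THF, −10 → 23 °C; then I2, −78 → 0 °C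
Reagents that add atoms: methylmagnesium bromide, C[Mg]Br; iodine, II
Why: Copper-catalysed anti carbomagnesiation of a propargylic alkoxide (Duboudin type) places methyl on the internal carbon and magnesium on the terminal carbon inside a five-membered chelate, cis to CH2O. Iodinolysis goes with retention, so iodine ends cis to the hydroxymethyl group.

Step 2
Reactants: 3 (Z)-3-iodo-2-methylprop-2-en-1-ol
Product: 4 [(1R,2R)-2-iodo-1-methylcyclopropyl]methanol
Conditions: Et2Zn, CH2I2, DME (gives Zn(CH2I)2·DME), (4R,5R)-2-butyl-N,N,N′,N′-tetramethyl-1,3,2-dioxaborolane-4,5-dicarboxamide (1.2 equiv), CH2Cl2, −10 → 23 °C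
Reagents that add atoms: diiodomethane, ICI
Why: Charette asymmetric Simmons–Smith cyclopropanation: the zinc alkoxide binds to boron and the amide groups steer Zn(CH2I)2 to one alkene face; the (4R,5R) ligand should give the (1R,2R) isomer, in the sense it shows with simple allylic alcohols. The addition is syn, so iodine stays cis to CH2OH; hydroxyl-directed zinc carbenoids are known to cyclopropanate (Z)-3-iodoallylic alcohols.

Step 3
Reactants: 4 [(1R,2R)-2-iodo-1-methylcyclopropyl]methanol
Product: 5 (1R,2R)-2-iodo-1-methylcyclopropane-1-carbaldehyde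
Conditions: Dess–Martin periodinane, NaHCO3, CH2Cl2, 0 → 23 °C
Reagents that add atoms: none
Why: Dess–Martin oxidation of a primary alcohol; the α-carbon is quaternary, so the aldehyde cannot epimerise.

Step 4
Reactants: 5 (1R,2R)-2-iodo-1-methylcyclopropane-1-carbaldehyde
Product: 6 (1R,2R)-1-iodo-2-(2-methoxyethenyl)-2-methylcyclopropane (E/Z mixture)
Conditions: Ph3P(CH2OMe)Cl, KOt-Bu, THF, 0 °C; then 5, −78 → 0 °C
Reagents that add atoms: (methoxymethyl)triphenylphosphonium chloride, COC[P+](c1ccccc1)(c1ccccc1)c1ccccc1.[Cl-]
Why: Wittig methoxymethylenation (one-carbon homologation); the alkene geometry is irrelevant because the enol ether is hydrolysed next.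

Step 5
Reactants: 6 (1R,2R)-1-iodo-2-(2-methoxyethenyl)-2-methylcyclopropane
Product: 7 2-[(1S,2R)-2-iodo-1-methylcyclopropyl]acetaldehyde
Conditions: 1 M aq. HCl, THF, 0 → 23 °C
Reagents that add atoms: water, O
Why: Acid hydrolysis of an enol ether through an oxocarbenium ion; the cation is separated from the ring by C4, so it is not cyclopropylcarbinyl and the ring should survive.

Step 6
Reactants: 7 2-[(1S,2R)-2-iodo-1-methylcyclopropyl]acetaldehyde
Product: 8 tert-butyl({(E)-2-[(1R,2R)-2-iodo-1-methylcyclopropyl]ethenyl}oxy)dimethylsilane
Conditions: TBSOTf, Et3N, CH2Cl2, −78 → 0 °C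
Reagents that add atoms: tert-butyldimethylsilyl trifluoromethanesulfonate, CC(C)(C)[Si](C)(C)OS(=O)(=O)C(F)(F)F
Why: Soft enolisation (silyl triflate and amine) at the only enolisable position; the β-substituent is a fully substituted ring carbon, so the E enol ether, which keeps it away from the silyloxy group, should dominate. No ketone is present yet, so no competing enolisation can occur.

Step 7
Reactants: 8 tert-butyl({(E)-2-[(1R,2R)-2-iodo-1-methylcyclopropyl]ethenyl}oxy)dimethylsilane; 9 2-bromo-3-methylcyclopent-2-en-1-one
Product: 12 2-[(1R,2S)-2-{(E)-2-[(tert-butyldimethylsilyl)oxy]ethenyl}-2-methylcyclopropyl]-3-methylcyclopent-2-en-1-one, via cyclopropyllithium 10 (not isolated), via cyclopropylzinc bromide 11 (not isolated)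
Conditions: t-BuLi (2.1 equiv), Et2O, −78 °C; ZnBr2, THF, −78 → 0 °C; then 9, Pd(P(t-Bu)3)2 (5 mol%), THF, 23 → 40 °C
Reagents that add atoms: none
Why: Iodine–lithium exchange gives a configurationally stable cyclopropyllithium; transmetalation to zinc and Negishi coupling with the α-bromoenone go with retention at C1, so the two alkenyl groups stay cis. The neutral, anhydrous conditions spare the silyl enol ether, and the organozinc does not attack the ketone.

Step 8
Reactants: 12 2-[(1R,2S)-2-{(E)-2-[(tert-butyldimethylsilyl)oxy]ethenyl}-2-methylcyclopropyl]-3-methylcyclopent-2-en-1-one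
Product: 13 (3aS,4R)-4-[(tert-butyldimethylsilyl)oxy]-3a,6-dimethyl-3,3a,4,7-tetrahydroazulen-1(2H)-one
Conditions: toluene (0.05 M, degassed, base-washed glass), 2,6-di-tert-butyl-4-methylphenol (cat.), 110 °C, sealed tube
Reagents that add atoms: none
Why: A concerted [3,3] sigmatropic (Cope) shift of the cis-1,2-dialkenylcyclopropane runs through the boat array in which both alkenes lie over the three-membered ring: the C1–C3 bond breaks as C5–C6 forms, and release of ring strain makes it irreversible. The closest known reaction type is the divinylcyclopropane–cycloheptadiene rearrangement of substrates with a fully substituted terminus or a cis substituent, which need heating. The seven-membered ring closes by pericyclic σ-bond formation between the two alkene termini, a four-atom ring expansion and not a polar cyclisation. C6 is controlled by the cyclopropane: the (1R,2S) cis geometry lets the enone alkene meet the enol ether with one face only, with the ring CH2 outside and the methyl inside, which gives 3aS. C5 is controlled by the E geometry of the enol ether, which puts the silyloxy group outside and therefore trans to the angular methyl (4R). The step needs the cis relationship on the ring, secured by the Z geometry of 3 and the stereospecific steps 2 and 7, and the E enol ether from step 6. A competing homodienyl hydrogen shift is excluded because the ring methyl is trans to the cyclopentenyl group. The product keeps the ketone conjugated with C10=C1, and the acyl group on the central carbon of one allyl unit should lower the barrier that the inside methyl raises.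

Step 9
Reactants: 13 (3aS,4R)-4-[(tert-butyldimethylsilyl)oxy]-3a,6-dimethyl-3,3a,4,7-tetrahydroazulen-1(2H)-one
Product: 14 (1R,3aS,4R)-4-[(tert-butyldimethylsilyl)oxy]-3a,6-dimethyl-1-(propan-2-yl)-1,2,3,3a,4,7-hexahydroazulen-1-ol
Conditions: i-PrMgCl, CeCl3 (dried), THF, −78 °C; aq. NH4Cl
Reagents that add atoms: isopropylmagnesium chloride, CC(C)[Mg]Cl
Why: Organocerium 1,2-addition (Imamoto conditions): the weakly basic i-PrCeCl2 should avoid deprotonation of the doubly allylic C2 methylene and conjugate addition. With C10 still sp2 the cyclopentenone is flat and the nearly perpendicular angular methyl screens the upper face, so isopropyl should enter from below and the hydroxyl should end cis to the methyl.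

Step 10
Reactants: 14 (1R,3aS,4R)-4-[(tert-butyldimethylsilyl)oxy]-3a,6-dimethyl-1-(propan-2-yl)-1,2,3,3a,4,7-hexahydroazulen-1-ol
Product: 17 (1R,3aS,4R,8R,8aR)-4-[(tert-butyldimethylsilyl)oxy]-3a,6-dimethyl-1-(propan-2-yl)-1,2,3,3a,4,7,8,8a-octahydroazulene-1,8-diol, via dimethylsilyl ether 15 (not isolated), via tricyclic oxasilolane 16 (not isolated)
Conditions: (HMe2Si)2NH, NH4Cl (cat.), 60 °C, then volatiles removed; Pt2(dvtms)3 (1 mol%; dvtms = 1,3-divinyl-1,1,3,3-tetramethyldisiloxane), toluene, 60 °C; then 30% H2O2, KF, KHCO3, THF–MeOH, 40 °C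
Reagents that add atoms: hydrogen peroxide, OO
Why: Tamao–Ito intramolecular hydrosilylation and oxidation: the Si–H tethered to the C9 oxygen can reach only C10=C1, so C3=C4 is left alone. Platinum-catalysed syn addition in the 5-endo mode puts silicon on C1 and hydrogen on C10 from the face of the C9 oxygen, which sets the cis ring fusion. Tamao oxidation then replaces silicon by hydroxyl with retention, giving the syn 1,3-diol.

Step 11
Reactants: 17 (1R,3aS,4R,8R,8aR)-4-[(tert-butyldimethylsilyl)oxy]-3a,6-dimethyl-1-(propan-2-yl)-1,2,3,3a,4,7,8,8a-octahydroazulene-1,8-diol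
Product: 18 (3R,3aS,8R,8aS)-8-[(tert-butyldimethylsilyl)oxy]-3-hydroxy-6,8a-dimethyl-3-(propan-2-yl)-2,3,3a,5,8,8a-hexahydroazulen-4(1H)-one
Conditions: Dess–Martin periodinane, NaHCO3, CH2Cl2, 0 °C; used at once
Reagents that add atoms: none
Why: Dess–Martin oxidation of the only secondary alcohol; the tertiary alcohol cannot be oxidised. Buffered, cold and brief handling should prevent retro-aldol cleavage, epimerisation at C10 and migration of the β,γ-alkene.

Step 12
Reactants: 18 (3R,3aS,8R,8aS)-8-[(tert-butyldimethylsilyl)oxy]-3-hydroxy-6,8a-dimethyl-3-(propan-2-yl)-2,3,3a,5,8,8a-hexahydroazulen-4(1H)-one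
Product: 19 (1R,3aS,4R,8S,8aR)-4-[(tert-butyldimethylsilyl)oxy]-3a,6-dimethyl-1-(propan-2-yl)-1,2,3,3a,4,7,8,8a-octahydroazulene-1,8-diol
Conditions: NaBH4, CeCl3·7H2O, MeOH, −78 °C
Reagents that add atoms: none
Why: Luche-type ketone reduction: hydride should attack C1 from the convex face of the cis-fused bicycle, anti to the isopropyl group that is cis-vicinal across C10. The hydroxyl therefore ends on the concave face, inverted relative to 17 (C1 now S).

Step 13
Reactants: 19 (1R,3aS,4R,8S,8aR)-4-[(tert-butyldimethylsilyl)oxy]-3a,6-dimethyl-1-(propan-2-yl)-1,2,3,3a,4,7,8,8a-octahydroazulene-1,8-diol; 20 4-methoxybenzoyl chloride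
Product: 21 (3R,3aR,4S,8R,8aS)-8-[(tert-butyldimethylsilyl)oxy]-3-hydroxy-6,8a-dimethyl-3-(propan-2-yl)-1,2,3,3a,4,5,8,8a-octahydroazulen-4-yl 4-methoxybenzoate
Conditions: DMAP, Et3N, CH2Cl2, 0 → 40 °C
Reagents that add atoms: none
Why: DMAP-catalysed acyl transfer to the secondary alcohol with retention at C1; the tertiary C9 alcohol is too hindered to react.

Step 14
Reactants: 21 (3R,3aR,4S,8R,8aS)-8-[(tert-butyldimethylsilyl)oxy]-3-hydroxy-6,8a-dimethyl-3-(propan-2-yl)-1,2,3,3a,4,5,8,8a-octahydroazulen-4-yl 4-methoxybenzoate
Product: 22 (3R,3aR,4S,8R,8aS)-3,8-dihydroxy-6,8a-dimethyl-3-(propan-2-yl)-1,2,3,3a,4,5,8,8a-octahydroazulen-4-yl 4-methoxybenzoate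
Conditions: HF·pyridine, pyridine, THF, 0 → 23 °C
Reagents that add atoms: none
Why: Fluoride cleavage of the silyl ether under buffered, non-basic conditions that leave the aryl ester in place and do not ionise the allylic carbinol.

Step 15
Reactants: 22 (3R,3aR,4S,8R,8aS)-3,8-dihydroxy-6,8a-dimethyl-3-(propan-2-yl)-1,2,3,3a,4,5,8,8a-octahydroazulen-4-yl 4-methoxybenzoate
Product: 23 (3R,3aR,4S,8aS)-3-hydroxy-6,8a-dimethyl-8-oxo-3-(propan-2-yl)-1,2,3,3a,4,5,8,8a-octahydroazulen-4-yl 4-methoxybenzoate
Conditions: Dess–Martin periodinane, NaHCO3, CH2Cl2, 0 → 23 °C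
Reagents that add atoms: none
Why: Dess–Martin oxidation of the allylic alcohol to the enone; the buffered, base-free medium protects the δ-acyloxy enone. The tertiary alcohol is inert and the adjacent C6 is quaternary, so no stereocentre is at risk.

## Compound list

1 | prop-2-yn-1-ol | C#CCO | starting material
2 | bromomagnesium (Z)-3-(bromomagnesio)-2-methylprop-2-en-1-olate | Br[Mg]OC/C(C)=C\[Mg]Br | intermediate
3 | (Z)-3-iodo-2-methylprop-2-en-1-ol | OC/C(C)=C\I | intermediate
4 | [(1R,2R)-2-iodo-1-methylcyclopropyl]methanol | I[C@@H]1C[C@]1(C)CO | intermediate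
5 | (1R,2R)-2-iodo-1-methylcyclopropane-1-carbaldehyde | I[C@@H]1C[C@]1(C)C=O | intermediate
6 | (1R,2R)-1-iodo-2-(2-methoxyethenyl)-2-methylcyclopropane (E/Z mixture) | I[C@@H]1C[C@]1(C)C=COC | intermediate
7 | 2-[(1S,2R)-2-iodo-1-methylcyclopropyl]acetaldehyde | I[C@@H]1C[C@]1(C)CC=O | intermediate
8 | tert-butyl({(E)-2-[(1R,2R)-2-iodo-1-methylcyclopropyl]ethenyl}oxy)dimethylsilane | I[C@@H]1C[C@]1(C)/C=C/O[Si](C)(C)C(C)(C)C | intermediate
9 | 2-bromo-3-methylcyclopent-2-en-1-one | O=C1CCC(C)=C1Br | starting material
10 | cyclopropyllithium from 8 (lithium in place of iodine, same configuration) | [Li][C@@H]1C[C@]1(C)/C=C/O[Si](C)(C)C(C)(C)C | intermediate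
11 | cyclopropylzinc bromide from 10 (same configuration) | Br[Zn][C@@H]1C[C@]1(C)/C=C/O[Si](C)(C)C(C)(C)C | intermediate
12 | 2-[(1R,2S)-2-{(E)-2-[(tert-butyldimethylsilyl)oxy]ethenyl}-2-methylcyclopropyl]-3-methylcyclopent-2-en-1-one | O=C1CCC(C)=C1[C@@H]2C[C@]2(C)/C=C/O[Si](C)(C)C(C)(C)C | intermediate
13 | (3aS,4R)-4-[(tert-butyldimethylsilyl)oxy]-3a,6-dimethyl-3,3a,4,7-tetrahydroazulen-1(2H)-one | O=C1CC[C@]2(C)[C@H](O[Si](C)(C)C(C)(C)C)C=C(C)CC=C12 | intermediate
14 | (1R,3aS,4R)-4-[(tert-butyldimethylsilyl)oxy]-3a,6-dimethyl-1-(propan-2-yl)-1,2,3,3a,4,7-hexahydroazulen-1-ol | CC1=C[C@@H](O[Si](C)(C)C(C)(C)C)[C@@]2(C)CC[C@@](O)(C(C)C)C2=CC1 | intermediate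
15 | dimethylsilyl ether of 14 at the C9 oxygen | CC1=C[C@@H](O[Si](C)(C)C(C)(C)C)[C@@]2(C)CC[C@@](O[SiH](C)C)(C(C)C)C2=CC1 | intermediate
16 | tricyclic oxasilolane (SiMe2 bridging the C9 oxygen and C1; H10 cis to the angular methyl) | C[Si]4(C)[C@@H]1CC(C)=C[C@@H](O[Si](C)(C)C(C)(C)C)[C@@]2(C)CC[C@@](O4)(C(C)C)[C@@H]12 | intermediate
17 | (1R,3aS,4R,8R,8aR)-4-[(tert-butyldimethylsilyl)oxy]-3a,6-dimethyl-1-(propan-2-yl)-1,2,3,3a,4,7,8,8a-octahydroazulene-1,8-diol | O[C@@H]1CC(C)=C[C@@H](O[Si](C)(C)C(C)(C)C)[C@@]2(C)CC[C@@](O)(C(C)C)[C@@H]12 | intermediate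
18 | (3R,3aS,8R,8aS)-8-[(tert-butyldimethylsilyl)oxy]-3-hydroxy-6,8a-dimethyl-3-(propan-2-yl)-2,3,3a,5,8,8a-hexahydroazulen-4(1H)-one | O=C1CC(C)=C[C@@H](O[Si](C)(C)C(C)(C)C)[C@@]2(C)CC[C@@](O)(C(C)C)[C@@H]12 | intermediate
19 | (1R,3aS,4R,8S,8aR)-4-[(tert-butyldimethylsilyl)oxy]-3a,6-dimethyl-1-(propan-2-yl)-1,2,3,3a,4,7,8,8a-octahydroazulene-1,8-diol | O[C@H]1CC(C)=C[C@@H](O[Si](C)(C)C(C)(C)C)[C@@]2(C)CC[C@@](O)(C(C)C)[C@@H]12 | intermediate
20 | 4-methoxybenzoyl chloride | COc1ccc(cc1)C(Cl)=O | starting material
21 | (3R,3aR,4S,8R,8aS)-8-[(tert-butyldimethylsilyl)oxy]-3-hydroxy-6,8a-dimethyl-3-(propan-2-yl)-1,2,3,3a,4,5,8,8a-octahydroazulen-4-yl 4-methoxybenzoate | COc1ccc(cc1)C(=O)O[C@H]1CC(C)=C[C@@H](O[Si](C)(C)C(C)(C)C)[C@@]2(C)CC[C@@](O)(C(C)C)[C@@H]12 | intermediate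
22 | (3R,3aR,4S,8R,8aS)-3,8-dihydroxy-6,8a-dimethyl-3-(propan-2-yl)-1,2,3,3a,4,5,8,8a-octahydroazulen-4-yl 4-methoxybenzoate | COc1ccc(cc1)C(=O)O[C@H]1CC(C)=C[C@@H](O)[C@@]2(C)CC[C@@](O)(C(C)C)[C@@H]12 | intermediate
23 | (3R,3aR,4S,8aS)-3-hydroxy-6,8a-dimethyl-8-oxo-3-(propan-2-yl)-1,2,3,3a,4,5,8,8a-octahydroazulen-4-yl 4-methoxybenzoate | COc1ccc(C(=O)O[C@H]2CC(C)=CC(=O)[C@@]3(C)CC[C@@](O)(C(C)C)[C@@H]23)cc1 | target

## Step count and least certain steps

Total step count: 15. Longest linear sequence: 15 steps (1 → 23); 9 and 20 are purchased.

**Step 8 (key step).** The methyl on the enone terminus has to sit inside, over the cyclopropane. If the barrier is too high, one-centre epimerisation of the ring, loss or isomerisation of the silyl enol ether, and drift of the skipped dienone into conjugation can overtake the [3,3] shift. The fallback takes the quaternary methyl out of the pericyclic step. It sets out from 8, which is lithiated and zincated as in step 7 and coupled with 2-bromocyclopent-2-en-1-one F1 to give the des-methyl dialkenylcyclopropane F2. F2 has no inside substituent and should rearrange under mild heating to the dienone F3. RhCl3·3H2O in ethanol moves the exocyclic C10=C1 bond into the ring fusion to give the enone F4. Me2CuLi with Me3SiCl then adds methyl to C6, anti to the neighbouring silyloxy group, to give the silyl enol ether F5. Pd(OAc)2 dehydrogenates F5 and the route is rejoined at 13.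

**Step 10.** The oxasilolane 16 is trans-fused to the cyclopentane. That strain can slow the Si–C bond-forming step, so that platinum hydride migrates the C10=C1 bond or the silyl ether is recovered. The fallback sets out from 14, which is treated with BH3·SMe2 to give the alkylborane F6 and oxidised with NaBO3 to 17. Borane should attack the convex face, and C4 of the other alkene is shielded by the silyloxy-bearing carbon next to it, but chemoselectivity is less secure than with the tether.

**Step 7.** Both partners are hindered. Slow transmetalation or reductive elimination would show up as protonation or homocoupling of the cyclopropyl metal, and the cyclopropyllithium might suffer oxygen-to-carbon silyl migration. The fallback joins the fragments before the ring exists. It sets out from 3, which is converted to its lithium alkoxide, exchanged with t-BuLi, zincated and coupled with 9 to give the dienol F7. The same dioxaborolane-controlled cyclopropanation gives the carbinol F8. Oxidation gives the aldehyde F9, methoxymethylenation the enol ether F10 and hydrolysis the aldehyde F11. Silylation with TBSOTf and Et3N at −78 °C, where the aldehyde should enolise before the hindered enone, returns to 12.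

**Step 9.** Facial discrimination may be poor if the C5 silyloxy group screens the lower face as much as the methyl screens the upper one, and proton abstraction at C2 may compete. The fallback sets out from 13. HF·pyridine gives the hydroxy dienone F12. Its magnesium alkoxide, formed with excess i-PrMgCl and CeCl3, removes the only bulky group from the lower face and can escort the reagent there, giving the diol F13. Selective silylation of the secondary hydroxyl with TBSOTf and 2,6-lutidine returns to 14.

**Step 12 (with step 11).** The β-hydroxy ketone 18 may cleave by retro-aldol reaction, epimerise at C10 towards the trans fusion or move its alkene into conjugation before it is reduced, and hydride delivery may be unselective. The fallback avoids the ketone. It sets out from 17, which is treated with 4-methoxybenzoic acid, PPh3 and diisopropyl azodicarboxylate (Mitsunobu inversion) to give 21 directly. The hindered approach of the acid and elimination towards C2 are the risks there.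

**Step 2.** The iodine-bearing alkene is deactivated, so cyclopropanation may be slow and a background reaction outside the boronate complex may erode the enantiomeric purity. The fallback sets out from 1. Carbomagnesiation as in step 1 with a Bu3SnCl quench gives the stannane F14. Its dioxaborolane-controlled cyclopropanation, the better-established substrate class, gives the stannylcyclopropane F15, and iododestannylation with I2 (retention) returns to 4.

Further compounds
F1 | step 8 | 2-bromocyclopent-2-en-1-one | O=C1CCC=C1Br
F2 | step 8 | 2-[(1R,2S)-2-{(E)-2-[(tert-butyldimethylsilyl)oxy]ethenyl}-2-methylcyclopropyl]cyclopent-2-en-1-one | O=C1CCC=C1[C@@H]2C[C@]2(C)/C=C/O[Si](C)(C)C(C)(C)C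
F3 | step 8 | (3aS,4R)-4-[(tert-butyldimethylsilyl)oxy]-6-methyl-3,3a,4,7-tetrahydroazulen-1(2H)-one | O=C1CC[C@@H]2[C@H](O[Si](C)(C)C(C)(C)C)C=C(C)CC=C12
F4 | step 8 | (4R)-4-[(tert-butyldimethylsilyl)oxy]-6-methyl-3,4,7,8-tetrahydroazulen-1(2H)-one | O=C1CCC2=C1CCC(C)=C[C@H]2O[Si](C)(C)C(C)(C)C
F5 | step 8 | (3aS,4R)-4-[(tert-butyldimethylsilyl)oxy]-3a,6-dimethyl-1-[(trimethylsilyl)oxy]-2,3,3a,4,7,8-hexahydroazulene | C[Si](C)(C)OC1=C2CCC(C)=C[C@@H](O[Si](C)(C)C(C)(C)C)[C@@]2(C)CC1
F6 | step 10 | C1 alkylborane of 14 with the C9 oxygen as its BH2 ester | B[C@@H]1CC(C)=C[C@@H](O[Si](C)(C)C(C)(C)C)[C@@]2(C)CC[C@@](OB)(C(C)C)[C@@H]12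
F7 | step 7 | 2-[(Z)-3-hydroxy-2-methylprop-1-en-1-yl]-3-methylcyclopent-2-en-1-one | OC/C(C)=C\C1=C(C)CCC1=O
F8 | step 7 | 2-[(1R,2S)-2-(hydroxymethyl)-2-methylcyclopropyl]-3-methylcyclopent-2-en-1-one | O=C1CCC(C)=C1[C@@H]2C[C@]2(C)CO
F9 | step 7 | (1S,2R)-1-methyl-2-(2-methyl-5-oxocyclopent-1-en-1-yl)cyclopropane-1-carbaldehyde | O=C1CCC(C)=C1[C@@H]2C[C@]2(C)C=O
F10 | step 7 | 2-[(1R,2S)-2-(2-methoxyethenyl)-2-methylcyclopropyl]-3-methylcyclopent-2-en-1-one (E/Z mixture) | O=C1CCC(C)=C1[C@@H]2C[C@]2(C)C=COC
F11 | step 7 | 2-[(1R,2R)-1-methyl-2-(2-methyl-5-oxocyclopent-1-en-1-yl)cyclopropyl]acetaldehyde | O=C1CCC(C)=C1[C@@H]2C[C@]2(C)CC=O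
F12 | step 9 | (3aS,4R)-4-hydroxy-3a,6-dimethyl-3,3a,4,7-tetrahydroazulen-1(2H)-one | O=C1CC[C@]2(C)[C@H](O)C=C(C)CC=C12
F13 | step 9 | (1R,3aS,4R)-3a,6-dimethyl-1-(propan-2-yl)-1,2,3,3a,4,7-hexahydroazulene-1,4-diol | CC1=C[C@@H](O)[C@@]2(C)CC[C@@](O)(C(C)C)C2=CC1
F0 | step 12 | none | none
F14 | step 2 | (Z)-2-methyl-3-(tributylstannyl)prop-2-en-1-ol | CCCC[Sn](CCCC)(CCCC)/C=C(C)\CO
F15 | step 2 | [(1R,2R)-1-methyl-2-(tributylstannyl)cyclopropyl]methanol | CCCC[Sn](CCCC)(CCCC)[C@@H]1C[C@]1(C)CO
A1 | alternative 1 | cis-hydrindanone trimethylsilyl enol ether carrying the C1 anisate and the C9 triethylsilyl ether | COc1ccc(cc1)C(=O)O[C@H]2CC(C)=C(O[Si](C)(C)C)[C@@]3(C)CC[C@@](O[Si](CC)(CC)CC)(C(C)C)[C@@H]23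
A2 | alternative 1 | C9 triethylsilyl ether of the target | COc1ccc(cc1)C(=O)O[C@H]2CC(C)=CC(=O)[C@@]3(C)CC[C@@](O[Si](CC)(CC)CC)(C(C)C)[C@@H]23
A3 | alternative 2 | 1-{3-[(tert-butyldimethylsilyl)oxy]-2-methylcyclohept-1-en-1-yl}prop-2-en-1-one | C=CC(=O)C1=C(C)[C@@H](O[Si](C)(C)C(C)(C)C)CCCC1
A4 | alternative 2 | bicyclo[5.3.0]decenone with angular methyl and C5 silyl ether, lacking the C3 methyl | O=C1CC[C@]2(C)[C@@H](O[Si](C)(C)C(C)(C)C)CCCC=C12
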